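**Remark (locants).** Cyclohexane carbons are C5 (CH carrying the 2-hydroxypropan-2-yl group), C6, C7, C8 (CH–CH3), C9 (spiro carbon) and C10 (quaternary, CH3 plus the three-carbon arm); C11 is the benzylic CH2. The six-membered carbocycle of the aromatic precursors is C1′ (CO2Me), C2′ (OH, later the tropone C=O), C3′ (CH3), C4′ (O), C5′ (C11) and C6′ (CH3). The β face of the cyclohexane is the face of the C10 methyl group.

## Analysis of the target

Compound 22 is a ring-A-seco drimane-type meroterpenoid. Its tropone carries a methyl ester (C1′), the carbonyl (C2′), two methyl groups (C3′, C6′) and one CH, and is fused through C4′–O and C5′–C11 to a dihydrofuran whose C9 is spiro to a cyclohexane. The cyclohexane holds four contiguous stereocentres (C5, C10, C9, C8): the C5 hydroxyisopropyl group, the C10 methyl, the C9 oxygen and the C8 methyl lie on the β face, the C10 propanoic acid arm and C11 on the α face. C9 and C10 are adjacent quaternary carbons, and the C8 methyl is axial and syn to the C10 methyl in the chair that keeps the C5 group equatorial, so C8 has the less stable configuration and needs kinetic control. Sensitive groups are the tropone (hydride, hydrogenation, hydroxide), the C9–O bond (a tertiary alkyl ether of a vinylogous acid, prone to acid ionisation), the tertiary alcohol (dehydration, or lactonisation onto the acid arm under acid) and the methyl ester. The synthesis is hard because of the spiro centre between C10 and C8 and the fully substituted tropone with four different substituents, neither of which tolerates strong acid late in the route. The strategy rests on one feature: C9 carries both the ether oxygen and C11, and these sit on the neighbouring ring carbons C4′ and C5′. Once the lone CH between C5′ and C6′ is excised and the tropone becomes a benzene ring, the O–C9–C11 array is what an ortho-iodophenol leaves when it adds across the exocyclic end of a 1,3-diene C11=C9–C8=C7. The benzene ring is then that of atraric acid 13, and the diene maps onto (S)-carvone 1 (carbonyl carbon = C9, enone alkene = C8=C7, stereocentre = C5, α′ carbon = C10).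

## Retrosynthetic reasoning

**22 ⇒ 20.** The carboxyl group is traced to the primary alcohol of 20. An ester on this arm would have to be cleaved by acid or hydroxide in the presence of the C9–O bond, the tertiary alcohol and the tropone. A primary alcohol is inert through the route and is raised to the acid last under neutral oxidative conditions.

**20 ⇒ 19 ⇒ 17 + 18.** The tropone is cut at the two bonds of its only CH (C6′–CH and CH–C5′). That carbon comes from chloroform 18: C-attack of a dihalocarbene on the phenoxide of 17 at C5′ (para to the oxygen) gives dienone 19, and a radical 3-exo addition with ring opening moves the carbon into the ring. This reduces the tropone to a hexasubstituted benzene with every substituent in place. The forward steps need para selectivity in the carbene capture and radical addition to C6′, not C4′.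

**17 ⇒ 16.** The C8–H and C7–H bonds are removed, because C8 must be sp2 in the annulation. The forward hydrogenation has to deliver hydrogen to the α face.

**16 ⇒ 12 + 14 (key disconnection).** The C5′–C11 and O–C9 bonds are cut together. This splits 16 into two fragments of similar size, removes the dihydrofuran ring and the spiro stereocentre in one operation, and leaves a diene whose only stereocentres (C5, C10) come from the chiral pool. Forward, an arylpalladium species from 14 must add to the unsubstituted exocyclic terminus of 12, and the ortho phenoxide must close on C9 from the β face.

**14 ⇒ 13.** The C–I bond is cut; C5′ is the only unsubstituted position of 13 and is activated by both hydroxyls.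

**12 ⇒ 10 + 11.** The C9=C11 bond is cut to the enone carbonyl of 10 and the one-carbon phosphonium salt 11, so the 1,3-diene comes from the carvone enone without moving the ring alkene.

**10 ⇒ 9 ⇒ 7.** Two C–O bonds are cut: the tertiary hydroxyl back to the isopropenyl group (Markovnikov) and the primary hydroxyl back to a terminal allyl group (anti-Markovnikov). The allyl group is oxidised first, while a hindered dialkylborane can tell the monosubstituted alkene from the isopropenyl group. The isopropenyl group is hydrated second, when it is the only unactivated alkene left.

**7 ⇒ 4 + 5, and 4 ⇒ 1 + 2.** The two C10–C bonds are cut to allyl bromide 5, iodomethane 2 and (S)-carvone 1. Methyl first and allyl second places the arm trans to the C5 substituent, as 22 requires. A conjugate-addition route to the arm is not used, because the cross-conjugated dienolate 6 would add twice to an acrylic acceptor and close a bicyclo[2.2.2]octanone.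

## Alternatives that were turned down

**Alternative 1:** The acid arm and the tertiary carbinol are folded back into the seven-membered lactone A1, which is traced to the 4,4-dimethyl trans-decalone ketal A2 by cutting the C4–O bond. The forward key step is a Baeyer–Villiger oxidation of A2 with a buffered peracid, in which the quaternary C4 migrates and ring A expands.
- For it: migratory aptitude makes the regiochemistry safe, the trans ring fusion fixes the C5/C10 relationship before the oxidation, and the lactone masks acid and tertiary alcohol in one neutral group.
- Against it: the step solves only the easy part of 22. After A1 the C9 ketal must still become a spiro centre carrying oxygen and C11, C8 still needs its methyl group, and the tropone is untouched. The spiro problem therefore returns later, on a more valuable intermediate, after a longer linear sequence (annulation, gem-dimethylation, ring-fusion control, ketalisation, oxidation).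
- Comparison: on C5/C10 relative configuration and on protection of the arm this alternative is as good as or better than the chosen route, which relies on 1,2-induction in step 2 and carries a free primary alcohol. The chosen route offers convergence instead: the spiro ring and C9 are made in one step from two fragments, and diene 12 is reached from 1 in five steps.

**Alternative 2:** The C9–C8 and C10–C5 bonds of the cyclohexane in A3 are cut, giving an intramolecular Diels–Alder reaction between an alkylidene benzofuran-3-one (C9=C10) and an ester-tethered (E,E)-diene (C5=C6–C7=C8). Forward, heat or a Lewis acid closes the cyclohexene and a fused seven-membered lactone at once.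
- For it: four stereocentres (C5, C8, C9, C10) and two rings form in one step, and C8 comes from the diene geometry, not from a face-selective hydrogenation. On C8 it is stronger than the chosen route.
- Against it: the dienophile is a tetrasubstituted, β,β-disubstituted enone; the ester tether prefers the s-trans form and must close a seven-membered ring; endo/exo and facial selectivity hang on one remote stereocentre in the tether. A3 then needs removal of the C11 ketone, saturation of C6=C7, conversion of the secondary lactone carbinol into the dimethyl carbinol, and cleavage of an aryl methyl ether before the ring expansion.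
- Comparison: the chosen route needs one stereochemical correction after its key step (C8) and no skeletal corrections; this alternative needs none at C8 but four or more functional-group corrections, and its key step is mechanistically less favourable.

**Alternative 3:** Two bonds of the seven-membered carbocycle of A4 are cut, those that join the two carbons of propyne A5 to the rest of the ring. Forward, a cationic rhodium catalyst in its monovalent state induces a 1,2-acyloxy shift in a tertiary propargylic pivalate attached to a cyclic enol ether, and the resulting five-carbon unit adds to A5 in a (5+2) sense to give cycloheptatriene A4.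
- For it: the ring is built with carbonyl oxygen, ester and methyl groups placed by connectivity, with no dearomatisation and no carbene selectivity question. On regiochemical definition of the tropone it is stronger than the chosen route.
- Against it: the enyne must already contain the spiro dihydrofuran with all four cyclohexane stereocentres, so the hard part is moved into a long linear sequence without being solved. An endocyclic trisubstituted enol ether is an untested ene partner here, the orientation of unsymmetrical A5 is uncertain, and A4 still needs deacylation and dehydrogenation to the tropone. It also carries a tert-butyl ester whose acidolysis threatens the C9–O bond.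
- Comparison: the chosen route takes the seven-membered ring from a cheap benzenoid in two late steps and uses its key step on the spiro centre.

Key step: step 7

## Route

Step 1
Reactants: 1 (S)-carvone; 2 iodomethane
Product: 4 6-methylcarvone (C6 epimer mixture), via lithium dienolate of carvone 3 (not isolated)
Conditions: LDA (LiN(i-Pr)2), THF, −78 °C; then MeI, −78 to 0 °C
Reagents that add atoms: iodomethane (compound 2), CI
Why: Kinetic deprotonation at C6 (α′) gives the cross-conjugated lithium dienolate 3, which is C-methylated (enolate alkylation); the C6 epimer mixture does not matter because this centre is enolised again in step 2.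

Step 2
Reactants: 4 6-methylcarvone; 5 allyl bromide
Product: 7 6-allyl-6-methylcarvone (allyl trans to the C5 isopropenyl group), via lithium dienolate of 6-methylcarvone 6 (not isolated)
Conditions: LDA (LiN(i-Pr)2), THF, −78 °C; then allyl bromide, −78 to 0 °C
Reagents that add atoms: allyl bromide (compound 5), C=CCBr
Why: The last α′ proton is removed and the tetrasubstituted dienolate 6 is alkylated anti to the adjacent C5 isopropenyl group (enolate alkylation under 1,2-induction), which puts the allyl group trans and the methyl cis to C5 and fixes quaternary C10. An allyl halide is used because acrylic esters add twice to such cross-conjugated dienolates (Michael–Michael closure to a bicyclo[2.2.2]octanone).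

Step 3
Reactants: 7 6-allyl-6-methylcarvone
Product: 9 hydroxypropyl enone, via B-alkyl disiamylborane 8 (not isolated)
Conditions: Sia2BH (from BH3·THF and 2-methylbut-2-ene), THF, 0 °C; then 30% H2O2, pH 7 phosphate buffer, 0 °C to rt
Reagents that add atoms: hydrogen peroxide, OO
Why: Brown hydroboration with the hindered dialkylborane is fast and anti-Markovnikov at the monosubstituted allyl alkene and slow at the 1,1-disubstituted isopropenyl group and the conjugated enone. Neutral buffered peroxide oxidises the C–B bond without epoxidising the enone.

Step 4
Reactants: 9 hydroxypropyl enone
Product: 10 enone diol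
Conditions: Co(acac)2 (cat.), PhSiH3, O2 (1 atm), THF, rt
Reagents that add atoms: dioxygen, O=O
Why: Mukaiyama hydration: hydrogen-atom transfer to the electron-rich 1,1-disubstituted alkene gives the tertiary radical, which is trapped by O2 and reduced to the Markovnikov tertiary alcohol. The electron-poor trisubstituted enone and the primary alcohol should not take part.

Step 5
Reactants: 10 enone diol; 11 methyltriphenylphosphonium bromide
Product: 12 exocyclic diene diol
Conditions: Ph3PCH3Br, KOtBu (excess), toluene, 0 to 90 °C
Reagents that add atoms: methyltriphenylphosphonium bromide (compound 11), C[P+](c1ccccc1)(c1ccccc1)c1ccccc1.[Br-]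
Why: Wittig methylenation with the non-stabilised ylide converts the hindered enone carbonyl (C9) into the exocyclic alkene C9=C11 and so gives the 1,3-diene. Both hydroxyls ride through as potassium alkoxides, and any ring–chain hemiketal equilibrium of the δ-hydroxy ketone drains through the open ketone.

Step 6
Reactants: 13 atraric acid
Product: 14 methyl 2,4-dihydroxy-5-iodo-3,6-dimethylbenzoate
Conditions: NIS, MeCN, 0 °C to rt
Reagents that add atoms: N-iodosuccinimide, O=C1CCC(=O)N1I
Why: Electrophilic aromatic iodination occurs at C5′, the only unsubstituted ring carbon, which is ortho to one hydroxyl and para to the other.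

Step 7
Reactants: 12 exocyclic diene diol; 14 methyl 2,4-dihydroxy-5-iodo-3,6-dimethylbenzoate
Product: 16 spiro dihydrobenzofuran cyclohexene (C9 oxygen cis to the C10 methyl), via allylpalladium iodide complex 15 (not isolated)
Conditions: Pd(OAc)2 (10 mol %), n-Bu4NCl, NaHCO3, DMF, 90 °C
Reagents that add atoms: none
Why: Pd(OAc)2 is reduced in the flask to zerovalent palladium, which inserts into the C–I bond of 14; the arylpalladium iodide adds syn across the exocyclic C11=C9 bond of 12 with the aryl group going to the unsubstituted C11, giving the π-allyl complex 15 over C9–C8–C7. The phenoxide oxygen ortho to the new benzylic carbon then attacks the C9 terminus and releases zerovalent palladium, while NaHCO3 takes up the HI. The closest known reaction is the Larock heteroannulation of 1,3-dienes by ortho-iodophenols to 2-alkenyl-2,3-dihydrobenzofurans. The ring closes by 5-exo attack of oxygen on the allyl terminus C9, which is preferred over 7-endo attack at C7. The C9 configuration is controlled by the face of carbopalladation: of the two half-chairs of 12, only the one with the C5 group equatorial and the C10 methyl axial has a face of C9 free of an axial neighbour (the α face), so palladium should arrive there, and outer-sphere attack of the phenoxide anti to palladium places oxygen on the β face, cis to the C10 methyl as in 22. This epimer also keeps the larger C11 substituent pseudo-axial and free of A(1,2) strain with the C8 methyl, so reversible ionisation of the allylic aryl ether by zerovalent palladium should drift toward it as well. The step needs carbopalladation at the 1,1-disubstituted terminus and not at C7, C–O closure faster than β-hydride elimination to an aryl triene, and no interference from the other hydroxyls: the C2′ hydroxyl is chelated to the ester and cannot reach C9, and the aliphatic hydroxyls are not ionised by NaHCO3.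

Step 8
Reactants: 16 spiro dihydrobenzofuran cyclohexene
Product: 17 spiro dihydrobenzofuran cyclohexane (C8 methyl on the β face)
Conditions: H2 (3 atm), PtO2, EtOAc, rt
Reagents that add atoms: none
Why: Heterogeneous syn hydrogenation of the trisubstituted C7=C8 alkene; delivery of hydrogen to the α face, anti to the axial C10 methyl that is syn-axial to C8 and anti to the ether oxygen, puts the C8 methyl on the β face as in 22. PtO2 is used in place of a palladium catalyst to limit hydrogenolysis of the allylic C9–O bond and alkene migration. The facial preference is a steric argument and is not secure, because the C11 methylene on the α face also flanks C8.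

Step 9
Reactants: 17 spiro dihydrobenzofuran cyclohexane; 18 chloroform
Product: 19 dichloromethyl dienone (both configurations at C5′)
Conditions: CHCl3, 15% aq. NaOH, 65 °C
Reagents that add atoms: chloroform (compound 18), ClC(Cl)Cl
Why: Abnormal Reimer–Tiemann reaction: the sodium phenoxide of 17 captures dichlorocarbene through C5′, which is para to the phenoxide oxygen and ortho to the ether oxygen; because C5′ is quaternary the adduct cannot rearomatise and is protonated to the 4-dichloromethylcyclohexa-2,5-dienone. The new sp3 centre forms without control but is destroyed in step 10, and the hindered, chelated aryl ester should resist hydroxide.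

Step 10
Reactants: 19 dichloromethyl dienone
Product: 20 tropone alcohol
Conditions: Bu3SnH, AIBN (cat.), NaHCO3, PhH, 80 °C
Reagents that add atoms: none
Why: Stannane-mediated radical ring expansion of a 4-dichloromethylcyclohexadienone to a tropone: chlorine abstraction gives an α-chloroalkyl radical that adds 3-exo to C6′, the β-carbon of the alkylidene β-keto ester and the more electron-poor of the two ring alkenes. Opening of the cyclopropane at the former C5′–C6′ bond inserts the carbon between them, and loss of the second chlorine (as HCl, taken up by NaHCO3) gives the tropone.

Step 11
Reactants: 20 tropone alcohol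
Product: 22 target acid CNP0448476.2, via tropone aldehyde 21 (not isolated)
Conditions: TEMPO (cat.), PhI(OAc)2, MeCN–pH 7 buffer, rt
Reagents that add atoms: water, O
Why: Oxoammonium-mediated oxidation takes the primary alcohol through aldehyde 21 and its hydrate to the carboxylic acid at about neutral pH. The tertiary alcohol cannot be oxidised, and the tropone, the methyl ester and the acid-labile C9–O bond see no acid, base or reductant.

## Compound list

1 | (S)-carvone, (5S)-2-methyl-5-(prop-1-en-2-yl)cyclohex-2-en-1-one | CC1=CC[C@@H](CC1=O)C(C)=C | starting material
2 | iodomethane | CI | starting material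
3 | lithium dienolate of 1 (C1–C6 enolate, cross-conjugated) | CC1=CC[C@@H](C=C1O[Li])C(C)=C | intermediate
4 | 6-methylcarvone, (5S)-2,6-dimethyl-5-(prop-1-en-2-yl)cyclohex-2-en-1-one, mixture of C6 epimers | CC1=CC[C@@H](C(C)C1=O)C(C)=C | intermediate
5 | allyl bromide (3-bromoprop-1-ene) | C=CCBr | starting material
6 | lithium dienolate of 4 (C1–C6 enolate) | CC1=CC[C@@H](C(C)=C1O[Li])C(C)=C | intermediate
7 | 6-allyl-6-methylcarvone: 2,6-dimethyl-6-(prop-2-en-1-yl)-5-(prop-1-en-2-yl)cyclohex-2-en-1-one, allyl trans and methyl cis to the isopropenyl group, C5 as in 1 | O=C1C(C)=CC[C@H](C(C)=C)[C@@]1(C)CC=C | intermediate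
8 | B-alkyl disiamylborane: bis(3-methylbutan-2-yl)borane carrying the propyl arm of 7 on boron | O=C1C(C)=CC[C@H](C(C)=C)[C@@]1(C)CCCB(C(C)C(C)C)C(C)C(C)C | intermediate
9 | 6-(3-hydroxypropyl)-2,6-dimethyl-5-(prop-1-en-2-yl)cyclohex-2-en-1-one, configuration as in 7 | O=C1C(C)=CC[C@H](C(C)=C)[C@@]1(C)CCCO | intermediate
10 | 5-(2-hydroxypropan-2-yl)-6-(3-hydroxypropyl)-2,6-dimethylcyclohex-2-en-1-one, hydroxypropyl arm trans to the hydroxyisopropyl group | O=C1C(C)=CC[C@H](C(C)(C)O)[C@@]1(C)CCCO | intermediate
11 | methyltriphenylphosphonium bromide | C[P+](c1ccccc1)(c1ccccc1)c1ccccc1.[Br-] | starting material
12 | exocyclic diene diol: 3-[6-(2-hydroxypropan-2-yl)-1,3-dimethyl-2-methylidenecyclohex-3-en-1-yl]propan-1-ol, arm trans to the hydroxyisopropyl group | C=C1C(C)=CC[C@H](C(C)(C)O)[C@@]1(C)CCCO | intermediate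
13 | atraric acid, methyl 2,4-dihydroxy-3,6-dimethylbenzoate | COC(=O)c1c(C)cc(O)c(C)c1O | starting material
14 | methyl 2,4-dihydroxy-5-iodo-3,6-dimethylbenzoate | COC(=O)c1c(C)c(I)c(O)c(C)c1O | intermediate
15 | allylpalladium iodide complex from 12 and 14 (aryl on C11; drawn as the C9 σ-bonded form, palladium on the α face) | COC(=O)c1c(C)c(C[C@]2([Pd]I)C(C)=CC[C@H](C(C)(C)O)[C@@]2(C)CCCO)c(O)c(C)c1O | intermediate
16 | spiro dihydrobenzofuran cyclohexene: C4′–O–C9 and C5′–C11–C9 ring, C7=C8 alkene, C9 oxygen cis to the C10 methyl and the C5 hydroxyisopropyl group, free C2′ phenol, 3-hydroxypropyl arm on C10 | COC(=O)c1c(C)c2c(c(C)c1O)O[C@]1(C2)C(C)=CC[C@H](C(C)(C)O)[C@@]1(C)CCCO | intermediate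
17 | spiro dihydrobenzofuran cyclohexane: as 16 with C7–C8 saturated, C8 methyl cis to the C9 oxygen and the C10 methyl | COC(=O)c1c(C)c2c(c(C)c1O)O[C@]1(C2)[C@H](C)CC[C@H](C(C)(C)O)[C@@]1(C)CCCO | intermediate
18 | chloroform | ClC(Cl)Cl | starting material
19 | dichloromethyl dienone: cyclohexa-2,5-dienone with C2′=O, sp3 C5′ carrying CHCl2 and C11, both configurations at C5′ | COC(=O)C1=C(C)C2(C(Cl)Cl)C(=C(C)C1=O)O[C@]1(C2)[C@H](C)CC[C@H](C(C)(C)O)[C@@]1(C)CCCO | intermediate
20 | tropone alcohol: the target skeleton with a 3-hydroxypropyl arm on C10 | COC(=O)c1c(C)cc2c(c(C)c1=O)O[C@]1(C2)[C@H](C)CC[C@H](C(C)(C)O)[C@@]1(C)CCCO | intermediate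
21 | tropone aldehyde: as 20 with the arm ending in CHO | COC(=O)c1c(C)cc2c(c(C)c1=O)O[C@]1(C2)[C@H](C)CC[C@H](C(C)(C)O)[C@@]1(C)CCC=O | intermediate
22 | CNP0448476.2: spiro tropone with C5 hydroxyisopropyl, C10 methyl, C9 oxygen and C8 methyl cis, and a propanoic acid arm on C10 | COC(=O)c1c(C)cc2c(c(C)c1=O)O[C@]1(C2)[C@H](C)CC[C@H](C(C)(C)O)[C@@]1(C)CCC(=O)O | target

## Step count and least certain steps

Total step count: 11. Longest linear sequence: 10 steps (steps 1–5 and 7–11); step 6 is the one-step branch to 14.

**Step 7 (key step).** The most likely failures are:
- loss of facial control at C9, through carbopalladation from the β face or through inner-sphere C–O reductive elimination on the palladium-bearing face;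
- β-hydride elimination from the allyl intermediate to an aryl triene;
- slow insertion of the doubly ortho-substituted arylpalladium species into the hindered diene, with protodeiodination taking over.

Fallback, from 12 and 14, returning at 16: the two bonds are made in separate operations. Compound 14 is acetylated (Ac2O, pyridine) to methyl 2,4-diacetoxy-5-iodo-3,6-dimethylbenzoate F1, which cannot cyclise. Heck coupling of F1 with 12 (Pd(OAc)2, P(o-tol)3, Et3N, DMF) then gives the C11-arylated triene diacetate F2, whose alkene geometry is of no consequence. Methanolysis (K2CO3, MeOH) frees the dienyl bis-phenol F3. The O–C9 bond is closed by hydroalkoxylation with palladium hydride from Pd(PPh3)4 and benzoic acid in toluene, which passes through the same allyl intermediate under reversible conditions that should favour the more stable C9 epimer, giving 16.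

**Step 8.** The most likely failure is poor facial selectivity: hydrogen may be delivered to the β face, helped by adsorption through the ether oxygen or the C5 carbinol, which gives the C8 epimer with an equatorial methyl. Hydrogenolysis of the allylic C9–O bond before saturation is the second risk.

Fallback, from 16, returning at 17: stereocontrol is moved from the substrate to the catalyst. The three hydroxyls are capped with N-(trimethylsilyl)imidazole to give the tris(trimethylsilyl) ether of 16 F4, which removes hydroxyl-directed delivery. F4 is hydrogenated in CH2Cl2 with the chiral iridium complex [Ir(cod)(L)]BArF (L = tBu-PHOX, whichever enantiomer is matched to α-face delivery) to the saturated tris(trimethylsilyl) ether F5. K2CO3 in MeOH removes the silyl groups and gives 17.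

**Step 9.** The most likely failures are carbene capture at the ortho carbons C3′ or C1′ in place of C5′, hydrolysis of the carbene outrunning C-attack so that conversion stalls, and slow saponification of the aryl ester in hot hydroxide.

Fallback, from 17, returning at 20: the one-carbon unit is delivered by a different carbene in a dry one-phase medium. The potassium phenoxide of 17 (KOtBu, THF) is treated with bromoform at −20 °C, so that dibromocarbene is generated next to the phenoxide without water or hydroxide, giving dibromomethyl dienone F6. F6 is taken through the conditions of step 10, where its weaker C–Br bonds start the radical chain more easily, and gives 20.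

**Step 5.** The most likely failure is no reaction at the carbonyl: it is shielded by the adjacent quaternary C10, and the ylide can act as a base (γ-deprotonation of the enone), so that 10 is recovered.

Fallback, from 10, returning at 12: Peterson olefination. Excess Me3SiCH2Li with CeCl3 (a weakly basic organocerium reagent) in THF at −78 °C adds to the carbonyl to give β-hydroxysilane F7 as a mixture at C9. KH in THF then causes syn elimination to the exocyclic alkene of 12.

## Further compounds

F1 | step 7 | methyl 2,4-diacetoxy-5-iodo-3,6-dimethylbenzoate | COC(=O)c1c(C)c(I)c(OC(C)=O)c(C)c1OC(C)=O
F2 | step 7 | C11-arylated triene diacetate (Heck product of F1 and 12, C11=C9 geometry not fixed) | COC(=O)c1c(C)c(C=C2C(C)=CC[C@H](C(C)(C)O)[C@@]2(C)CCCO)c(OC(C)=O)c(C)c1OC(C)=O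
F3 | step 7 | dienyl bis-phenol (deacetylated F2) | COC(=O)c1c(C)c(C=C2C(C)=CC[C@H](C(C)(C)O)[C@@]2(C)CCCO)c(O)c(C)c1O
F4 | step 8 | tris(trimethylsilyl) ether of 16 | COC(=O)c1c(C)c2c(c(C)c1O[Si](C)(C)C)O[C@]1(C2)C(C)=CC[C@H](C(C)(C)O[Si](C)(C)C)[C@@]1(C)CCCO[Si](C)(C)C
F5 | step 8 | tris(trimethylsilyl) ether of 17 | COC(=O)c1c(C)c2c(c(C)c1O[Si](C)(C)C)O[C@]1(C2)[C@H](C)CC[C@H](C(C)(C)O[Si](C)(C)C)[C@@]1(C)CCCO[Si](C)(C)C
F6 | step 9 | dibromomethyl dienone (both configurations at C5′) | COC(=O)C1=C(C)C2(C(Br)Br)C(=C(C)C1=O)O[C@]1(C2)[C@H](C)CC[C@H](C(C)(C)O)[C@@]1(C)CCCO
F7 | step 5 | β-hydroxysilane from 10 (both configurations at C9) | C[Si](C)(C)CC1(O)C(C)=CC[C@H](C(C)(C)O)[C@@]1(C)CCCO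
A1 | alternative 1 | ring-A seven-membered lactone ketal | O=C1CC[C@@]2(C)C3(OCCO3)CCC[C@@H]2C(C)(C)O1
A2 | alternative 1 | 4,4-dimethyl trans-decalone ketal (C3 ketone, C9 ethylene ketal) | O=C1CC[C@@]2(C)C3(OCCO3)CCC[C@@H]2C1(C)C
A3 | alternative 2 | spiro benzofuranone cyclohexene fused to the seven-membered lactone | COC(=O)c1c(C)c2c(c(C)c1OC)O[C@]1(C2=O)[C@H](C)C=C[C@@H]2[C@@H](C)OC(=O)CC[C@@]12C
A4 | alternative 3 | pivaloyloxy cycloheptatriene | COC(=O)C1=C(OC(=O)C(C)(C)C)C(C)=C2O[C@]3(CC2C=C1C)[C@H](C)CC[C@H](C(C)(C)O[Si](CC)(CC)CC)[C@@]3(C)CCC(=O)OC(C)(C)C
A5 | alternative 3 | propyne | CC#C
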